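**Retrosynthetic overview**

1. The strategy rests on ring C, the benzene ring of the chroman (C4a, C5, C6, C7, C8, C8a). Its oxygens on C7 and C8a are meta to each other, C4a carries the ring D carbon C4 and C5 carries C2 of the benzofuran, which is the pattern an aldol-folded 1,3,5-triketone leaves (ring A = benzo ring of the benzofuran, ring B = furan, ring D = dihydropyran).
2. Endgame disconnections: the two benzyl ethers on ring A (BCl3), then O1–C2 of ring D (the phenol oxygen on C8a adding across a prenyl group on C4a).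
3. Key disconnection: C4a–C5 of ring C, opened to triketone 16, whose benzofuranyl ketone carbon becomes C5 and whose chain methylene becomes C4a.
4. Triketone 16 comes from benzofuran ester 11 and the dianion of diketone 14 (acetylacetone plus prenyl bromide). Ester 11 comes from phenol 1 by O-prenylation, Claisen rearrangement, ortho-formylation and annulation with ethyl bromoacetate.
5. Ring order: A (bought), B (step 4), C (step 7), D (step 8).

Key step: step 7

Remark on the chemistry: the target has no stereocentre, so no step has to control configuration. The 1,3-dicarbonyl compounds are drawn as keto forms although they are expected to exist largely as enols.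

**Route**

Step 1
Reactants: 1 3,5-bis(benzyloxy)phenol; 2 1-bromo-3-methylbut-2-ene
Product: 3 1,3-bis(benzyloxy)-5-[(3-methylbut-2-en-1-yl)oxy]benzene
Conditions: K2CO3, acetone, reflux
Reagents that add atoms: none
Why: Williamson ether synthesis, in which the phenoxide of 1 displaces bromide from the primary allylic halide at oxygen (SN2) while the benzyl ethers are inert to carbonate.

Step 2
Reactants: 3 1,3-bis(benzyloxy)-5-[(3-methylbut-2-en-1-yl)oxy]benzene
Product: 5 3,5-bis(benzyloxy)-2-(2-methylbut-3-en-2-yl)phenol, via ortho-dienone 4 (not isolated)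
Conditions: PhNEt2, 190 °C, sealed tube, Ar
Reagents that add atoms: none
Why: Aromatic Claisen rearrangement, a [3,3]-sigmatropic shift that delivers the allyl unit with inversion to one of the two equivalent ortho carbons, after which dienone 4 should tautomerise quickly in the basic amine solvent to the ortho-(1,1-dimethylallyl)phenol.

Step 3
Reactants: 5 3,5-bis(benzyloxy)-2-(2-methylbut-3-en-2-yl)phenol
Product: 7 4,6-bis(benzyloxy)-2-hydroxy-3-(2-methylbut-3-en-2-yl)benzaldehyde, via hydroxymethylphenol 6 (not isolated)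
Conditions: MgCl2, Et3N, (CH2O)n, MeCN, reflux; then 1 M HCl
Reagents that add atoms: formaldehyde (from paraformaldehyde), C=O
Why: Casnati–Skattebøl ortho-formylation, in which the magnesium phenoxide directs formaldehyde to the only free ortho carbon and the chelated salicyl alkoxide 6 is oxidised to the aldehyde by hydride transfer to a second formaldehyde, the para carbon staying untouched.

Step 4
Reactants: 7 4,6-bis(benzyloxy)-2-hydroxy-3-(2-methylbut-3-en-2-yl)benzaldehyde; 8 ethyl bromoacetate
Product: 11 ethyl 4,6-bis(benzyloxy)-7-(2-methylbut-3-en-2-yl)-1-benzofuran-2-carboxylate, via aryloxyacetate 9 (not isolated), via hydroxydihydrobenzofuran 10 (not isolated)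
Conditions: K2CO3, DMF, 100 °C
Reagents that add atoms: none
Why: Rap–Stoermer-type annulation, in which O-alkylation of the phenoxide by the α-bromo ester is followed by intramolecular aldol addition of the ester enolate to the ortho-formyl group and by dehydration driven by aromatisation of ring B.

Step 5
Reactants: 12 pentane-2,4-dione; 2 1-bromo-3-methylbut-2-ene
Product: 14 8-methylnon-7-ene-2,4-dione, via dilithium dienediolate 13 (not isolated)
Conditions: LiN(i-Pr)2 (2.1 equiv), THF, 0 °C; then 2, 0 °C; 1 M HCl
Reagents that add atoms: none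
Why: Terminal alkylation of a β-diketone dianion, in which the methyl-derived carbanion of 13 is far more nucleophilic than the delocalised central enolate and attacks the primary allylic bromide by SN2, so only the methyl carbon is prenylated.

Step 6
Reactants: 14 8-methylnon-7-ene-2,4-dione; 11 ethyl 4,6-bis(benzyloxy)-7-(2-methylbut-3-en-2-yl)-1-benzofuran-2-carboxylate
Product: 16 1-[4,6-bis(benzyloxy)-7-(2-methylbut-3-en-2-yl)-1-benzofuran-2-yl]-9-methyldec-8-ene-1,3,5-trione, via dilithium dienediolate 15 (not isolated)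
Conditions: 14 (3 equiv), LiN(i-Pr)2 (6 equiv), THF, −78 → 0 °C; then 11, 0 → 25 °C; 1 M HCl
Reagents that add atoms: none
Why: Claisen-type acylation of a β-diketone dianion by an ester, in which the second deprotonation of 14 should occur at the methyl group and not at the more substituted methylene, the terminal carbanion adds to the ester with loss of ethoxide, and the triketone formed is deprotonated at once by the excess dianion and so protected from a second addition.

Step 7
Reactants: 16 1-[4,6-bis(benzyloxy)-7-(2-methylbut-3-en-2-yl)-1-benzofuran-2-yl]-9-methyldec-8-ene-1,3,5-trione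
Product: 18 5-[4,6-bis(benzyloxy)-7-(2-methylbut-3-en-2-yl)-1-benzofuran-2-yl]-4-(3-methylbut-2-en-1-yl)benzene-1,3-diol, via cyclic aldol 17 (not isolated)
Conditions: 2 M aq. KOH, MeOH (degassed), Ar, 25 → 45 °C; then cold 1 M HCl to pH 5
Reagents that add atoms: none
Why: In aqueous hydroxide the triketone is held as a polyenolate whose chain-end enolate carbon C6 (the methylene between the C5 carbonyl and the homoprenyl residue, future C4a) adds to the benzofuranyl ketone carbon C1 (future C5) to give cyclic aldol 17, and E1cB loss of hydroxide followed by enolisation of the cyclohexenedione gives the resorcinol, the gain of aromaticity making the sequence irreversible. The closest known reaction type is the biomimetic base-mediated aldol aromatisation of 1,3,5-triketones to resorcinols (the orcinol-type fold), here with a methylene in place of a methyl nucleophile and an aroyl carbonyl as acceptor. Ring C is closed in a six-membered (enolendo)-exo-trig aldol addition, which is a favoured mode. No stereocentre is left, because the carbinol and methine centres of 17 are both lost on dehydration and aromatisation. The step needs carbon to win over oxygen cyclisation and a single regiochemistry: the aryl ketone has no α-hydrogen on its arene side and every other carbon–carbonyl pairing would give a four-membered ring, so this is the only aldol open to the chain, while the fully ionised enolate in water without acid should not close to the 4-pyranone that acid would favour. Degassed solutions protect the electron-rich resorcinolate from air, and the moderate temperature limits retro-Claisen cleavage by hydroxide.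

Step 8
Reactants: 18 5-[4,6-bis(benzyloxy)-7-(2-methylbut-3-en-2-yl)-1-benzofuran-2-yl]-4-(3-methylbut-2-en-1-yl)benzene-1,3-diol
Product: 19 5-[4,6-bis(benzyloxy)-7-(2-methylbut-3-en-2-yl)-1-benzofuran-2-yl]-2,2-dimethyl-3,4-dihydro-2H-chromen-7-ol
Conditions: Amberlyst 15, CH2Cl2, 25 °C
Reagents that add atoms: none
Why: Acid-catalysed intramolecular Markovnikov hydroalkoxylation of an ortho-prenylphenol, in which protonation of the trisubstituted alkene gives a tertiary cation that only the adjacent hydroxyl can reach in a six-membered closure, whereas the vinyl group of the 1,1-dimethylallyl unit would need a secondary cation and has no free neighbouring hydroxyl while ring A is benzylated.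

Step 9
Reactants: 19 5-[4,6-bis(benzyloxy)-7-(2-methylbut-3-en-2-yl)-1-benzofuran-2-yl]-2,2-dimethyl-3,4-dihydro-2H-chromen-7-ol
Product: 20 2-(7-hydroxy-2,2-dimethyl-3,4-dihydro-2H-chromen-5-yl)-7-(2-methylbut-3-en-2-yl)-1-benzofuran-4,6-diol
Conditions: BCl3, pentamethylbenzene, CH2Cl2, −78 °C; then MeOH, aq. NaHCO3
Reagents that add atoms: none
Why: Lewis-acid cleavage of aryl benzyl ethers by BCl3 at low temperature, with pentamethylbenzene trapping the benzyl cation by Friedel–Crafts alkylation so that neither the electron-rich rings nor the terminal alkene are benzylated, and with the chroman ether and the alkene expected to survive the short exposure at −78 °C.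

**Compound list**

1 | 3,5-bis(benzyloxy)phenol | Oc1cc(OCc2ccccc2)cc(OCc2ccccc2)c1 | starting material
2 | 1-bromo-3-methylbut-2-ene (prenyl bromide) | CC(C)=CCBr | starting material
3 | 1,3-bis(benzyloxy)-5-[(3-methylbut-2-en-1-yl)oxy]benzene | CC(C)=CCOc1cc(OCc2ccccc2)cc(OCc2ccccc2)c1 | intermediate
4 | 3,5-bis(benzyloxy)-6-(2-methylbut-3-en-2-yl)cyclohexa-2,4-dien-1-one (racemic) | C=CC(C)(C)C1C(=O)C=C(OCc2ccccc2)C=C1OCc1ccccc1 | intermediate (not isolated)
5 | 3,5-bis(benzyloxy)-2-(2-methylbut-3-en-2-yl)phenol | C=CC(C)(C)c1c(O)cc(OCc2ccccc2)cc1OCc1ccccc1 | intermediate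
6 | 3,5-bis(benzyloxy)-2-(hydroxymethyl)-6-(2-methylbut-3-en-2-yl)phenol (present as its magnesium salt) | C=CC(C)(C)c1c(O)c(CO)c(OCc2ccccc2)cc1OCc1ccccc1 | intermediate (not isolated)
7 | 4,6-bis(benzyloxy)-2-hydroxy-3-(2-methylbut-3-en-2-yl)benzaldehyde | C=CC(C)(C)c1c(O)c(C=O)c(OCc2ccccc2)cc1OCc1ccccc1 | intermediate
8 | ethyl bromoacetate | CCOC(=O)CBr | starting material
9 | ethyl 2-[3,5-bis(benzyloxy)-2-formyl-6-(2-methylbut-3-en-2-yl)phenoxy]acetate | CCOC(=O)COc1c(C=O)c(OCc2ccccc2)cc(OCc2ccccc2)c1C(C)(C)C=C | intermediate (not isolated)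
10 | ethyl 4,6-bis(benzyloxy)-3-hydroxy-7-(2-methylbut-3-en-2-yl)-2,3-dihydro-1-benzofuran-2-carboxylate (racemic diastereomer mixture) | CCOC(=O)C1Oc2c(C(C)(C)C=C)c(OCc3ccccc3)cc(OCc3ccccc3)c2C1O | intermediate (not isolated)
11 | ethyl 4,6-bis(benzyloxy)-7-(2-methylbut-3-en-2-yl)-1-benzofuran-2-carboxylate | CCOC(=O)c1cc2c(OCc3ccccc3)cc(OCc3ccccc3)c(C(C)(C)C=C)c2o1 | intermediate
12 | pentane-2,4-dione (acetylacetone) | CC(=O)CC(C)=O | starting material
13 | dilithium penta-1,3-diene-2,4-diolate (dianion of 12) | [Li+].[Li+].C=C([O-])C=C(C)[O-] | intermediate (not isolated)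
14 | 8-methylnon-7-ene-2,4-dione | CC(=O)CC(=O)CCC=C(C)C | intermediate
15 | dilithium 8-methylnona-1,3,7-triene-2,4-diolate (dianion of 14) | [Li+].[Li+].C=C([O-])C=C([O-])CCC=C(C)C | intermediate (not isolated)
16 | 1-[4,6-bis(benzyloxy)-7-(2-methylbut-3-en-2-yl)-1-benzofuran-2-yl]-9-methyldec-8-ene-1,3,5-trione | C=CC(C)(C)c1c(OCc2ccccc2)cc(OCc2ccccc2)c2cc(C(=O)CC(=O)CC(=O)CCC=C(C)C)oc12 | intermediate
17 | 5-[4,6-bis(benzyloxy)-7-(2-methylbut-3-en-2-yl)-1-benzofuran-2-yl]-5-hydroxy-4-(3-methylbut-2-en-1-yl)cyclohexane-1,3-dione (racemic diastereomer mixture, present as enolate) | C=CC(C)(C)c1c(OCc2ccccc2)cc(OCc2ccccc2)c2cc(C3(O)CC(=O)CC(=O)C3CC=C(C)C)oc12 | intermediate (not isolated)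
18 | 5-[4,6-bis(benzyloxy)-7-(2-methylbut-3-en-2-yl)-1-benzofuran-2-yl]-4-(3-methylbut-2-en-1-yl)benzene-1,3-diol | C=CC(C)(C)c1c(OCc2ccccc2)cc(OCc2ccccc2)c2cc(-c3cc(O)cc(O)c3CC=C(C)C)oc12 | intermediate
19 | 5-[4,6-bis(benzyloxy)-7-(2-methylbut-3-en-2-yl)-1-benzofuran-2-yl]-2,2-dimethyl-3,4-dihydro-2H-chromen-7-ol | C=CC(C)(C)c1c(OCc2ccccc2)cc(OCc2ccccc2)c2cc(-c3cc(O)cc4c3CCC(C)(C)O4)oc12 | intermediate
20 | 2-(7-hydroxy-2,2-dimethyl-3,4-dihydro-2H-chromen-5-yl)-7-(2-methylbut-3-en-2-yl)-1-benzofuran-4,6-diol | C=CC(C)(C)c1c(O)cc(O)c2cc(-c3cc(O)cc4c3CCC(C)(C)O4)oc12 | target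

**Step count**

Total: 9 steps. Longest linear sequence: 8 steps (1, 2, 3, 4, 6, 7, 8, 9); step 5 is a one-step branch.

**Steps most likely to fail**

Step 7 (aldol aromatisation). The chain may be cut by retro-Claisen attack of hydroxide, may close through an enol oxygen to a 4-pyranone, or may close slowly because a secondary enolate carbon has to attack a conjugated, electron-rich aroyl carbonyl. The fallback gives up the aldol and joins a ready-made ring C/D unit to C2 of the benzofuran by Suzuki–Miyaura coupling. It sets out from ester 11 and comes back to the route at target 20.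
- Benzofuran partner: saponification of 11 (LiOH, THF/MeOH/H2O) should give 4,6-bis(benzyloxy)-7-(2-methylbut-3-en-2-yl)-1-benzofuran-2-carboxylic acid F1. Protodecarboxylation (Ag2CO3, AcOH, DMSO, 120 °C) should give 4,6-bis(benzyloxy)-7-(2-methylbut-3-en-2-yl)-1-benzofuran F2. Lithiation at C2 (n-BuLi, THF, −78 °C) gives 4,6-bis(benzyloxy)-2-lithio-7-(2-methylbut-3-en-2-yl)-1-benzofuran F3, which is quenched with 2-isopropoxy-4,4,5,5-tetramethyl-1,3,2-dioxaborolane to give 2-[4,6-bis(benzyloxy)-7-(2-methylbut-3-en-2-yl)-1-benzofuran-2-yl]-4,4,5,5-tetramethyl-1,3,2-dioxaborolane F4.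
- Ring C/D partner: phloroglucinol and 3-methylbut-2-enoic acid (both bought) in MeSO3H/P2O5 should give 5,7-dihydroxy-2,2-dimethylchroman-4-one F5, whose regiochemistry is unambiguous because phloroglucinol is threefold symmetric. Benzylation of the non-chelated hydroxyl (BnBr, K2CO3, acetone) should give 7-(benzyloxy)-5-hydroxy-2,2-dimethylchroman-4-one F6. Ionic hydrogenation of the aryl ketone (Et3SiH, CF3CO2H) should give 7-(benzyloxy)-2,2-dimethyl-3,4-dihydro-2H-chromen-5-ol F7, and Tf2O/pyridine should give 7-(benzyloxy)-2,2-dimethyl-3,4-dihydro-2H-chromen-5-yl trifluoromethanesulfonate F8.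
- Coupling and return: F4 and F8 (Pd(OAc)2, 2-dicyclohexylphosphino-2',6'-dimethoxybiphenyl, K3PO4, toluene/H2O, 80 °C) should give 7-(benzyloxy)-5-[4,6-bis(benzyloxy)-7-(2-methylbut-3-en-2-yl)-1-benzofuran-2-yl]-2,2-dimethyl-3,4-dihydro-2H-chromene F9. The conditions of step 9, with a third equivalent of BCl3 and scavenger, should then give 20.

Step 2 (Claisen rearrangement). The allyl unit may migrate on from the crowded ortho dienone to the para carbon by a Cope shift, or the hindered ortho-(1,1-dimethylallyl)phenol may rearrange further or cyclise onto its own hydroxyl at the temperature needed. The fallback moves the sigmatropic step to the aldehyde stage, where the liberated hydroxyl is tied up at once in a hydrogen bond to the formyl group. It sets out from phenol 1 and comes back at aldehyde 7. Ortho-formylation of 1 (MgCl2, Et3N, (CH2O)n, MeCN, reflux; the two ortho carbons are equivalent) should give 2,4-bis(benzyloxy)-6-hydroxybenzaldehyde F10. O-prenylation with 2 (K2CO3, DMF) should give 2,4-bis(benzyloxy)-6-[(3-methylbut-2-en-1-yl)oxy]benzaldehyde F11. Heating F11 (PhNEt2, 190 °C) should move the allyl unit to the only free ortho carbon and give 7, which continues with step 4.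

Step 6 (dianion acylation). The second deprotonation of 14 may take place in part at the internal methylene instead of the methyl group, and proton transfer from the product to the dianion may stall the conversion. The fallback inverts the order of the two carbon–carbon bond formations so that each anion has only one terminal site. It sets out from ester 11 and dianion 13 (made as in step 5, three equivalents) and comes back at triketone 16. Acylation of 13 by 11 should give 1-[4,6-bis(benzyloxy)-7-(2-methylbut-3-en-2-yl)-1-benzofuran-2-yl]hexane-1,3,5-trione F12. Three equivalents of LiN(i-Pr)2 (THF, 0 °C) convert F12 into its trilithium trienolate F13, whose only terminal carbanion is alkylated by one equivalent of 2 to give 16.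

**Further compounds**

F1 | step 7 | 4,6-bis(benzyloxy)-7-(2-methylbut-3-en-2-yl)-1-benzofuran-2-carboxylic acid | C=CC(C)(C)c1c(OCc2ccccc2)cc(OCc2ccccc2)c2cc(C(=O)O)oc12
F2 | step 7 | 4,6-bis(benzyloxy)-7-(2-methylbut-3-en-2-yl)-1-benzofuran | C=CC(C)(C)c1c(OCc2ccccc2)cc(OCc2ccccc2)c2ccoc12
F3 | step 7 | 4,6-bis(benzyloxy)-2-lithio-7-(2-methylbut-3-en-2-yl)-1-benzofuran | [Li]c1cc2c(OCc3ccccc3)cc(OCc3ccccc3)c(C(C)(C)C=C)c2o1
F4 | step 7 | 2-[4,6-bis(benzyloxy)-7-(2-methylbut-3-en-2-yl)-1-benzofuran-2-yl]-4,4,5,5-tetramethyl-1,3,2-dioxaborolane | C=CC(C)(C)c1c(OCc2ccccc2)cc(OCc2ccccc2)c2cc(B3OC(C)(C)C(C)(C)O3)oc12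
F5 | step 7 | 5,7-dihydroxy-2,2-dimethylchroman-4-one | CC1(C)CC(=O)c2c(O)cc(O)cc2O1
F6 | step 7 | 7-(benzyloxy)-5-hydroxy-2,2-dimethylchroman-4-one | CC1(C)CC(=O)c2c(O)cc(OCc3ccccc3)cc2O1
F7 | step 7 | 7-(benzyloxy)-2,2-dimethyl-3,4-dihydro-2H-chromen-5-ol | CC1(C)CCc2c(O)cc(OCc3ccccc3)cc2O1
F8 | step 7 | 7-(benzyloxy)-2,2-dimethyl-3,4-dihydro-2H-chromen-5-yl trifluoromethanesulfonate | CC1(C)CCc2c(OS(=O)(=O)C(F)(F)F)cc(OCc3ccccc3)cc2O1
F9 | step 7 | 7-(benzyloxy)-5-[4,6-bis(benzyloxy)-7-(2-methylbut-3-en-2-yl)-1-benzofuran-2-yl]-2,2-dimethyl-3,4-dihydro-2H-chromene | C=CC(C)(C)c1c(OCc2ccccc2)cc(OCc2ccccc2)c2cc(-c3cc(OCc4ccccc4)cc4c3CCC(C)(C)O4)oc12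
F10 | step 2 | 2,4-bis(benzyloxy)-6-hydroxybenzaldehyde | O=Cc1c(O)cc(OCc2ccccc2)cc1OCc1ccccc1
F11 | step 2 | 2,4-bis(benzyloxy)-6-[(3-methylbut-2-en-1-yl)oxy]benzaldehyde | CC(C)=CCOc1cc(OCc2ccccc2)cc(OCc2ccccc2)c1C=O
F12 | step 6 | 1-[4,6-bis(benzyloxy)-7-(2-methylbut-3-en-2-yl)-1-benzofuran-2-yl]hexane-1,3,5-trione | C=CC(C)(C)c1c(OCc2ccccc2)cc(OCc2ccccc2)c2cc(C(=O)CC(=O)CC(C)=O)oc12
F13 | step 6 | trilithium trienolate of F12 | [Li+].[Li+].[Li+].C=C([O-])C=C([O-])C=C([O-])c1cc2c(OCc3ccccc3)cc(OCc3ccccc3)c(C(C)(C)C=C)c2o1
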